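**Retrosynthetic overview**

1. Target 23 comes from its 6,3',4'-tris-MOM ether 22 by acidic loss of the three MOM groups.
2. Number the benzoxepine O1, C2, C3(Me)=C4, C5, C5a, C6, C7, C8, C9, C9a. The C8 hydroxyl and the C7 acyl carbon are neighbours on the benzo ring and together make up the O and C=O of one carboxylic acid. A C7–C8 aryne from silyl triflate 15, polarised by the C6 oxygen next to C7, therefore takes up protected dihydrocaffeic acid 18 with O going to C8 and the acyl group to C7.
3. Silicon enters 15 at C7, the one ring C–H lying between two carbamates (on the C6 and C8 oxygens of 8). The less hindered C8 oxygen is then triflated and the C6 oxygen receives MOM.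
4. Diol 7 comes from ring-closing metathesis of the C-allyl/O-methallyl diene 5, which is set up by a symmetric Claisen rearrangement on a phloroglucinol bis-MOM ether.
5. Ring order: benzo ring from phloroglucinol, oxepine ring in step 5 (the only ring built), catechol ring from dihydrocaffeic acid; no stereocentre.

Key step: step 12

Assumption: the C3=C4 alkene can only be cis inside the seven-membered ring and the target has no stereocentre, so no stereocontrol is needed; anhydrous phloroglucinol is used.

**Route**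

Step 1
Reactants: 1 phloroglucinol
Product: 2 3,5-bis(methoxymethoxy)phenol
Conditions: MOMCl (2.0 equiv), iPr2NEt (2.2 equiv), DMF, 0 °C to rt; chromatography, mono-ether resubmitted
Reagents that add atoms: chloromethyl methyl ether (MOMCl), COCCl
Why: O-alkylation of the phenoxides with a hard alkoxymethyl chloride (Williamson-type etherification) should give a statistical mixture of ethers from which the bis-ether, with one free hydroxyl, is separated.

Step 2
Reactants: 2 3,5-bis(methoxymethoxy)phenol
Product: 3 1-(allyloxy)-3,5-bis(methoxymethoxy)benzene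
Conditions: allyl bromide, K2CO3, acetone, reflux
Reagents that add atoms: allyl bromide, C=CCBr
Why: Williamson ether synthesis on the single free phenol should proceed cleanly under carbonate conditions.

Step 3
Reactants: 3 1-(allyloxy)-3,5-bis(methoxymethoxy)benzene
Product: 4 2-allyl-3,5-bis(methoxymethoxy)phenol
Conditions: N,N-diethylaniline, 190 °C
Reagents that add atoms: none
Why: In this aromatic Claisen rearrangement ([3,3]-sigmatropic shift) the two ortho positions are equivalent by symmetry, so a single ortho-allyl phenol should form, and the freed hydroxyl is by construction the oxygen next to the allyl group (future O1).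

Step 4
Reactants: 4 2-allyl-3,5-bis(methoxymethoxy)phenol
Product: 5 2-allyl-1,5-bis(methoxymethoxy)-3-(2-methylallyloxy)benzene
Conditions: 3-bromo-2-methylpropene, K2CO3, DMF, rt to 50 °C
Reagents that add atoms: 3-bromo-2-methylprop-1-ene (methallyl bromide), C=C(C)CBr
Why: Williamson etherification of the only phenol places the methallyl group on the oxygen ortho to the C-allyl group.

Step 5
Reactants: 5 2-allyl-1,5-bis(methoxymethoxy)-3-(2-methylallyloxy)benzene
Product: 6 6,8-bis(methoxymethoxy)-3-methyl-2,5-dihydro-1-benzoxepine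
Conditions: second-generation Grubbs catalyst (5 mol%), 1,4-benzoquinone (10 mol%), CH2Cl2, 40 °C
Reagents that add atoms: none
Why: Ring-closing metathesis of the terminal and the 1,1-disubstituted alkene should close the seven-membered oxepine with loss of ethylene, the trisubstituted C3=C4 alkene being cis by ring constraint and benzoquinone suppressing alkene migration.

Step 6
Reactants: 6 6,8-bis(methoxymethoxy)-3-methyl-2,5-dihydro-1-benzoxepine
Product: 7 3-methyl-2,5-dihydro-1-benzoxepine-6,8-diol
Conditions: 3 M HCl, MeOH, 45 °C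
Reagents that add atoms: none
Why: Acid-catalysed acetal methanolysis removes both MOM groups, while the ring allyl aryl ether, which would ionise only to a non-tertiary allyl cation, should survive.

Step 7
Reactants: 7 3-methyl-2,5-dihydro-1-benzoxepine-6,8-diol
Product: 8 3-methyl-2,5-dihydro-1-benzoxepine-6,8-diyl bis(N-isopropylcarbamate)
Conditions: i-PrNCO (2.5 equiv), Et3N (0.3 equiv), CH2Cl2, rt
Reagents that add atoms: isopropyl isocyanate, CC(C)N=C=O
Why: Amine-catalysed addition of phenols to an isocyanate (carbamate formation) is driven to both hydroxyls, so no selectivity is asked of this step.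

Step 8
Reactants: 8 3-methyl-2,5-dihydro-1-benzoxepine-6,8-diyl bis(N-isopropylcarbamate)
Product: 12 3-methyl-7-(trimethylsilyl)-2,5-dihydro-1-benzoxepine-6,8-diyl bis(N-isopropylcarbamate), via doubly N-silylated bis-carbamate 9 (not isolated), via C7 aryllithium 10 (not isolated), via N-silylated C7 silane 11 (not isolated)
Conditions: TBSOTf (2.2 equiv), TMEDA, Et2O, 0 °C to rt; n-BuLi (1.5 equiv), TMEDA, −78 °C; TMSCl, −78 °C to rt; aq. NaHSO4 work-up
Reagents that add atoms: chlorotrimethylsilane, C[Si](C)(C)Cl
Why: In this directed ortho-metalation the N–H groups are masked in the flask by silylation, C7 is the only ring C–H flanked by two carbamates and should be lithiated in preference to C9 (one carbamate and the ring ether), and the cold silyl chloride quench forestalls the anionic Fries shift.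

Step 9
Reactants: 12 3-methyl-7-(trimethylsilyl)-2,5-dihydro-1-benzoxepine-6,8-diyl bis(N-isopropylcarbamate)
Product: 14 6-hydroxy-3-methyl-7-(trimethylsilyl)-2,5-dihydro-1-benzoxepin-8-yl trifluoromethanesulfonate, via silyl resorcinol 13 (not isolated)
Conditions: DBU (3 equiv), Et2NH (2.5 equiv), MeCN, 40 °C; then PhNTf2 (1.0 equiv), 0 °C to rt
Reagents that add atoms: N-phenylbis(trifluoromethanesulfonimide) (PhNTf2), O=S(=O)(N(c1ccccc1)S(=O)(=O)C(F)(F)F)C(F)(F)F
Why: E1cB cleavage of the secondary carbamates (isocyanate trapped by Et2NH) frees both phenoxides, and one equivalent of the bulky sulfonimide should sulfonylate the C8 oxygen (flanked by silicon and hydrogen) in preference to the C6 oxygen (flanked by silicon and the C5 methylene).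

Step 10
Reactants: 14 6-hydroxy-3-methyl-7-(trimethylsilyl)-2,5-dihydro-1-benzoxepin-8-yl trifluoromethanesulfonate
Product: 15 6-(methoxymethoxy)-3-methyl-7-(trimethylsilyl)-2,5-dihydro-1-benzoxepin-8-yl trifluoromethanesulfonate
Conditions: MOMCl, iPr2NEt, CH2Cl2, 0 °C to 40 °C
Reagents that add atoms: chloromethyl methyl ether (MOMCl), COCCl
Why: Base-mediated O-alkylation with the small alkoxymethyl chloride should reach the hindered C6 phenol without touching the aryl triflate or the aryl silane.

Step 11
Reactants: 16 3-(3,4-dihydroxyphenyl)propanoic acid (dihydrocaffeic acid)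
Product: 18 3-[3,4-bis(methoxymethoxy)phenyl]propanoic acid, via methoxymethyl ester 17 (not isolated)
Conditions: MOMCl (3.5 equiv), iPr2NEt, CH2Cl2, 0 °C to rt; then LiOH, THF/MeOH/H2O, rt; cold 1 M HCl to pH 4
Reagents that add atoms: chloromethyl methyl ether (MOMCl), COCCl; lithium hydroxide, [Li+].[OH-]
Why: Exhaustive alkylation protects both phenols and the acid, and saponification then cleaves only the labile acyloxymethyl ester while the aryl MOM ethers stay.

Step 12
Reactants: 15 6-(methoxymethoxy)-3-methyl-7-(trimethylsilyl)-2,5-dihydro-1-benzoxepin-8-yl trifluoromethanesulfonate; 18 3-[3,4-bis(methoxymethoxy)phenyl]propanoic acid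
Product: 22 1-[8-hydroxy-6-(methoxymethoxy)-3-methyl-2,5-dihydro-1-benzoxepin-7-yl]-3-[3,4-bis(methoxymethoxy)phenyl]propan-1-one, via benzoxepine aryne 19 (not isolated), via ortho-caesio aryl ester 20 (not isolated), via benzoxete alkoxide 21 (not isolated)
Conditions: CsF (4 equiv), 18 (1.5 equiv), THF, 125 °C, sealed tube
Reagents that add atoms: none
Why: Fluoride attacks silicon in 15 and triflate leaves from C8 to give the C7–C8 aryne 19; the caesium carboxylate formed from 18 and CsF adds through oxygen at C8 to give the C7 carbanion 20, which attacks its own ester carbonyl to form the four-membered alkoxide 21, and this opens by C–O cleavage to the ortho-acyl phenoxide, protonated on work-up to 22. The closest known reaction is the fluoride-induced insertion of arynes into the C–O bond of carboxylic acids to give ortho-hydroxyaryl ketones, in mechanism an anionic Fries shift that needs no added base. No lasting ring is closed, the only cyclisation being the transient 4-exo-trig closure of 20 to 21, and no stereocentre is formed. Regiocontrol is needed in the carboxylate addition and comes from the C6 methoxymethoxy oxygen, whose inductive pull makes C8 the electrophilic aryne carbon and stabilises charge at C7, as in 3-alkoxybenzynes. Acyl migration should win over protonation of 20 to the plain aryl ester in hot aprotic THF, where the only proton carrier is poorly soluble CsHF2. Because the acyl group can travel only to the carbon that carried silicon, acylation at C9 is excluded.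

Step 13
Reactants: 22 1-[8-hydroxy-6-(methoxymethoxy)-3-methyl-2,5-dihydro-1-benzoxepin-7-yl]-3-[3,4-bis(methoxymethoxy)phenyl]propan-1-one
Product: 23 1-(6,8-dihydroxy-3-methyl-2,5-dihydro-1-benzoxepin-7-yl)-3-(3,4-dihydroxyphenyl)propan-1-one (CNP0203471.0)
Conditions: 3 M HCl, MeOH/THF, 45 °C
Reagents that add atoms: none
Why: Acid-catalysed acetal methanolysis should remove the C6 and the two catechol MOM groups, while the ring allyl aryl ether, further deactivated by the para acyl group, stays intact.

**Compound list**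

1 | phloroglucinol (benzene-1,3,5-triol) | Oc1cc(O)cc(O)c1 | starting material
2 | 3,5-bis(methoxymethoxy)phenol | COCOc1cc(O)cc(OCOC)c1 | intermediate
3 | 1-(allyloxy)-3,5-bis(methoxymethoxy)benzene | C=CCOc1cc(OCOC)cc(OCOC)c1 | intermediate
4 | 2-allyl-3,5-bis(methoxymethoxy)phenol | C=CCc1c(O)cc(OCOC)cc1OCOC | intermediate
5 | 2-allyl-1,5-bis(methoxymethoxy)-3-(2-methylallyloxy)benzene | C=CCc1c(OCC(C)=C)cc(OCOC)cc1OCOC | intermediate
6 | 6,8-bis(methoxymethoxy)-3-methyl-2,5-dihydro-1-benzoxepine | CC1=CCc2c(cc(OCOC)cc2OCOC)OC1 | intermediate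
7 | 3-methyl-2,5-dihydro-1-benzoxepine-6,8-diol | CC1=CCc2c(cc(O)cc2O)OC1 | intermediate
8 | 3-methyl-2,5-dihydro-1-benzoxepine-6,8-diyl bis(N-isopropylcarbamate) | CC1=CCc2c(cc(OC(=O)NC(C)C)cc2OC(=O)NC(C)C)OC1 | intermediate
9 | N,N'-bis(tert-butyldimethylsilyl) derivative of 8 (not isolated) | CC1=CCc2c(cc(OC(=O)N(C(C)C)[Si](C)(C)C(C)(C)C)cc2OC(=O)N(C(C)C)[Si](C)(C)C(C)(C)C)OC1 | intermediate
10 | C7 aryllithium of 9 (not isolated) | CC1=CCc2c(cc(OC(=O)N(C(C)C)[Si](C)(C)C(C)(C)C)c([Li])c2OC(=O)N(C(C)C)[Si](C)(C)C(C)(C)C)OC1 | intermediate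
11 | 7-(trimethylsilyl) derivative of 9 (not isolated) | CC1=CCc2c(cc(OC(=O)N(C(C)C)[Si](C)(C)C(C)(C)C)c([Si](C)(C)C)c2OC(=O)N(C(C)C)[Si](C)(C)C(C)(C)C)OC1 | intermediate
12 | 3-methyl-7-(trimethylsilyl)-2,5-dihydro-1-benzoxepine-6,8-diyl bis(N-isopropylcarbamate) | CC1=CCc2c(cc(OC(=O)NC(C)C)c([Si](C)(C)C)c2OC(=O)NC(C)C)OC1 | intermediate
13 | 3-methyl-7-(trimethylsilyl)-2,5-dihydro-1-benzoxepine-6,8-diol (not isolated) | CC1=CCc2c(cc(O)c([Si](C)(C)C)c2O)OC1 | intermediate
14 | 6-hydroxy-3-methyl-7-(trimethylsilyl)-2,5-dihydro-1-benzoxepin-8-yl trifluoromethanesulfonate | CC1=CCc2c(cc(OS(=O)(=O)C(F)(F)F)c([Si](C)(C)C)c2O)OC1 | intermediate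
15 | 6-(methoxymethoxy)-3-methyl-7-(trimethylsilyl)-2,5-dihydro-1-benzoxepin-8-yl trifluoromethanesulfonate | CC1=CCc2c(cc(OS(=O)(=O)C(F)(F)F)c([Si](C)(C)C)c2OCOC)OC1 | intermediate
16 | 3-(3,4-dihydroxyphenyl)propanoic acid (dihydrocaffeic acid) | O=C(O)CCc1ccc(O)c(O)c1 | starting material
17 | methoxymethyl 3-[3,4-bis(methoxymethoxy)phenyl]propanoate (not isolated) | COCOC(=O)CCc1ccc(OCOC)c(OCOC)c1 | intermediate
18 | 3-[3,4-bis(methoxymethoxy)phenyl]propanoic acid | O=C(O)CCc1ccc(OCOC)c(OCOC)c1 | intermediate
19 | 6-(methoxymethoxy)-3-methyl-7,8-didehydro-2,5-dihydro-1-benzoxepine, the C7–C8 aryne (not isolated) | CC1=CCC2=C(OCOC)C#CC=C2OC1 | intermediate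
20 | caesium salt of the C7 carbanion of 6-(methoxymethoxy)-3-methyl-2,5-dihydro-1-benzoxepin-8-yl 3-[3,4-bis(methoxymethoxy)phenyl]propanoate (not isolated) | CC1=CCc2c(cc(OC(=O)CCc3ccc(OCOC)c(OCOC)c3)[c-]c2OCOC)OC1.[Cs+] | intermediate
21 | caesium alkoxide of the benzoxete fused across C7–C8, carrying the 2-arylethyl chain on the alkoxide carbon (not isolated) | CC1=CCc2c(cc3OC([O-])(CCc4ccc(OCOC)c(OCOC)c4)c3c2OCOC)OC1.[Cs+] | intermediate
22 | 1-[8-hydroxy-6-(methoxymethoxy)-3-methyl-2,5-dihydro-1-benzoxepin-7-yl]-3-[3,4-bis(methoxymethoxy)phenyl]propan-1-one | CC1=CCc2c(cc(O)c(C(=O)CCc3ccc(OCOC)c(OCOC)c3)c2OCOC)OC1 | intermediate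
23 | 1-(6,8-dihydroxy-3-methyl-2,5-dihydro-1-benzoxepin-7-yl)-3-(3,4-dihydroxyphenyl)propan-1-one | CC1=CCc2c(cc(O)c(C(=O)CCc3ccc(O)c(O)c3)c2O)OC1 | target

**Step count and risks**

Total step count: 13. Longest linear sequence: 12 steps (steps 1 to 10, 12 and 13, from phloroglucinol 1); step 11 is a one-step branch.

Steps most likely to fail:

Step 12. The C7 carbanion may pick up a proton before the acyl shift, which stops the sequence at the C8 aryl ester, or the carboxylate may add at C7 and erode the regiocontrol. The fallback makes the C7–acyl bond by directed metalation; it sets out from acid 18 and bis-carbamate 8 and comes back at target 23. Acid 18 is coupled with N,O-dimethylhydroxylamine hydrochloride (EDC·HCl, Et3N, CH2Cl2) to give the N-methoxy-N-methylamide F1. Bis-carbamate 8 is N-silylated and lithiated at C7 as in step 8 (through 9 and 10), and aryllithium 10 is quenched at −78 °C with F1 to give the doubly N-silylated C7 ketone F2. Aqueous NaHSO4 work-up removes the silyl groups and gives the bis-carbamate ketone F3. DBU and Et2NH in MeCN at 40 °C then cleave both carbamates to give the 6,8-dihydroxy ketone F4, which still carries the two catechol MOM ethers, and HCl in MeOH gives 23.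

Step 9. Both phenoxides may be sulfonylated, or the reagent may not discriminate well enough between the C8 and the C6 oxygen. The fallback tells the two oxygens apart before silicon enters; it sets out from diol 7 and comes back at silyl triflate 15. One equivalent of isopropyl isocyanate (Et3N cat., CH2Cl2, 0 °C) should carbamoylate the unhindered C8 hydroxyl to give the mono-carbamate F5, and MOMCl with iPr2NEt then protects the C6 hydroxyl to give the MOM ether F6. N-silylation in the flask (TBSOTf, TMEDA) gives the N-silyl carbamate F7, and n-BuLi/TMEDA at −78 °C lithiates C7 between the carbamate and the MOM ether to give the aryllithium F8. TMSCl gives the N-silylated silane F9, and work-up gives the silyl carbamate F10. DBU and Et2NH release the phenol F11, which PhNTf2 converts into 15 in the same flask, now with a single phenoxide present.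

Step 8. The double N-silylation may stay incomplete so that residual N–H consumes the base, or base may be lost to the benzylic and allylic C5 methylene. The fallback uses tertiary carbamates, which need no N-protection, and removes them reductively; it sets out from diol 7 and comes back at silyl resorcinol 13, which is then isolated and triflated with PhNTf2 as in the second half of step 9. Et2NCOCl with K2CO3 in MeCN at reflux gives the bis(N,N-diethylcarbamate) F12. s-BuLi/TMEDA in THF at −78 °C gives the C7 aryllithium F13, which is quenched cold with TMSCl to give the silane F14. LiAlH4 in THF then cleaves both carbamates to give 13.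

**Further compounds**

F1 | step 12 | N-methoxy-N-methyl-3-[3,4-bis(methoxymethoxy)phenyl]propanamide | CON(C)C(=O)CCc1ccc(OCOC)c(OCOC)c1
F2 | step 12 | 7-{3-[3,4-bis(methoxymethoxy)phenyl]propanoyl}-3-methyl-2,5-dihydro-1-benzoxepine-6,8-diyl bis[N-(tert-butyldimethylsilyl)-N-isopropylcarbamate] | CC1=CCc2c(cc(OC(=O)N(C(C)C)[Si](C)(C)C(C)(C)C)c(C(=O)CCc3ccc(OCOC)c(OCOC)c3)c2OC(=O)N(C(C)C)[Si](C)(C)C(C)(C)C)OC1
F3 | step 12 | 7-{3-[3,4-bis(methoxymethoxy)phenyl]propanoyl}-3-methyl-2,5-dihydro-1-benzoxepine-6,8-diyl bis(N-isopropylcarbamate) | CC1=CCc2c(cc(OC(=O)NC(C)C)c(C(=O)CCc3ccc(OCOC)c(OCOC)c3)c2OC(=O)NC(C)C)OC1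
F4 | step 12 | 1-(6,8-dihydroxy-3-methyl-2,5-dihydro-1-benzoxepin-7-yl)-3-[3,4-bis(methoxymethoxy)phenyl]propan-1-one | CC1=CCc2c(cc(O)c(C(=O)CCc3ccc(OCOC)c(OCOC)c3)c2O)OC1
F5 | step 9 | 6-hydroxy-3-methyl-2,5-dihydro-1-benzoxepin-8-yl N-isopropylcarbamate | CC1=CCc2c(cc(OC(=O)NC(C)C)cc2O)OC1
F6 | step 9 | 6-(methoxymethoxy)-3-methyl-2,5-dihydro-1-benzoxepin-8-yl N-isopropylcarbamate | CC1=CCc2c(cc(OC(=O)NC(C)C)cc2OCOC)OC1
F7 | step 9 | 6-(methoxymethoxy)-3-methyl-2,5-dihydro-1-benzoxepin-8-yl N-(tert-butyldimethylsilyl)-N-isopropylcarbamate | CC1=CCc2c(cc(OC(=O)N(C(C)C)[Si](C)(C)C(C)(C)C)cc2OCOC)OC1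
F8 | step 9 | C7 aryllithium of F7 | CC1=CCc2c(cc(OC(=O)N(C(C)C)[Si](C)(C)C(C)(C)C)c([Li])c2OCOC)OC1
F9 | step 9 | 6-(methoxymethoxy)-3-methyl-7-(trimethylsilyl)-2,5-dihydro-1-benzoxepin-8-yl N-(tert-butyldimethylsilyl)-N-isopropylcarbamate | CC1=CCc2c(cc(OC(=O)N(C(C)C)[Si](C)(C)C(C)(C)C)c([Si](C)(C)C)c2OCOC)OC1
F10 | step 9 | 6-(methoxymethoxy)-3-methyl-7-(trimethylsilyl)-2,5-dihydro-1-benzoxepin-8-yl N-isopropylcarbamate | CC1=CCc2c(cc(OC(=O)NC(C)C)c([Si](C)(C)C)c2OCOC)OC1
F11 | step 9 | 6-(methoxymethoxy)-3-methyl-7-(trimethylsilyl)-2,5-dihydro-1-benzoxepin-8-ol | CC1=CCc2c(cc(O)c([Si](C)(C)C)c2OCOC)OC1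
F12 | step 8 | 3-methyl-2,5-dihydro-1-benzoxepine-6,8-diyl bis(N,N-diethylcarbamate) | CC1=CCc2c(cc(OC(=O)N(CC)CC)cc2OC(=O)N(CC)CC)OC1
F13 | step 8 | C7 aryllithium of F12 | CC1=CCc2c(cc(OC(=O)N(CC)CC)c([Li])c2OC(=O)N(CC)CC)OC1
F14 | step 8 | 3-methyl-7-(trimethylsilyl)-2,5-dihydro-1-benzoxepine-6,8-diyl bis(N,N-diethylcarbamate) | CC1=CCc2c(cc(OC(=O)N(CC)CC)c([Si](C)(C)C)c2OC(=O)N(CC)CC)OC1
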